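(The readings were computed with constants of no real substance, and the scatter is random.)

The ratio of complex with two exchanged to complex with one exchanged at the last reading was 0.128 in midnight and 0.380 in winter, and that difference told me which of my two reckonings to trust. Incoming ligand replaces leaving ligand on the starting complex, one site after another.

| flask | starting complex | incoming ligand | remark | time |
|---|---|---|---|---|
| noon | 31 mM | 2 equiv | run made earlier |  |
| midnight | 31 mM | 1 equiv | run made earlier |  |
| winter | 31 mM | 4 equiv | run made earlier |  |
| spring | 16 mM | 2 equiv | run made earlier |  |
| alpha | 31 mM | 2.00 equiv (fed, over 6.40 min) | all but incoming ligand at the start; incoming ligand goes in evenly over 6.40 min, the run ends at 8.0 min | 8.0 min |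
| eta | 31 mM | 2.00 equiv | a single well-mixed tank run continuously and read at steady state, 8.0 min in it on average |  |
| delta | 31 mM | 2.00 equiv | a closed flask charged with all of it at once and left for 8.0 min | 8.0 min |
| theta | 31 mM (fed, over 6.40 min) | 2.00 equiv | a stirred flask in which starting complex is dosed at a steady rate over 6.40 min without added volume, worked up at 8.0 min | 8.0 min |

| run | time / min | complex with one exchanged / % | complex with two exchanged / % |
|---|---|---|---|
| noon | 1.00 | 15.3 | 0.4 |
| noon | 2.00 | 24.2 | 1.9 |
| noon | 3.00 | 28.0 | 4.7 |
| noon | 4.00 | 29.5 | 5.2 |
| noon | 5.00 | 28.7 | 6.8 |
| midnight | 0.417 | 4.2 | 0.1 |
| midnight | 1.33 | 10.8 | 0.6 |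
| midnight | 2.00 | 14.4 | 0.6 |
| midnight | 3.00 | 18.7 | 1.5 |
| midnight | 5.00 | 22.6 | 2.9 |
| winter | 0.417 | 14.2 | 0.4 |
| winter | 1.33 | 29.8 | 3.9 |
| winter | 2.00 | 33.5 | 6.3 |
| winter | 3.00 | 32.9 | 8.6 |
| winter | 5.00 | 24.5 | 9.3 |
| spring | 1.00 | 9.7 | 0 |
| spring | 2.00 | 16.2 | 1.0 |
| spring | 3.00 | 20.4 | 1.7 |
| spring | 4.00 | 24.5 | 2.7 |
| spring | 5.00 | 26.7 | 4.0 |

(each reading ± 0.3 percentage points)

- the stated concentrations are those of everything mixed, before any reaction; amounts are the same in each set-up
- the feed brings no volume worth counting
- the earlier runs were made in a closed, stirred flask
- a reading or a percentage of complex with one exchanged counts all its forms, free or not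

- the set-up with the highest share of complex with one exchanged in all that became complex with one exchanged or complex with two exchanged or complex with three exchanged or complex with four exchanged, at the outlet or at the end ("none" if the first two lie within 2 percentage points) (alpha / eta / delta / theta / none)
- share of complex with one exchanged in all that became complex with one exchanged or complex with two exchanged or complex with three exchanged or complex with four exchanged, at the outlet or at the end, alpha
- share of complex with one exchanged in all that became complex with one exchanged or complex with two exchanged or complex with three exchanged or complex with four exchanged, at the outlet or at the end, eta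
- share of complex with one exchanged in all that became complex with one exchanged or complex with two exchanged or complex with three exchanged or complex with four exchanged, at the outlet or at the end, delta
- share of complex with one exchanged in all that became complex with one exchanged or complex with two exchanged or complex with three exchanged or complex with four exchanged, at the outlet or at the end, theta

I wanted the share for delta. Where complex with one exchanged stands about level, as at noon, what has gone onward is N times what stands, so the share is one over one plus N. N counts onward lifetimes: the pseudo-first-order onward rate at the ligand present, times the time.

Noon had used at least 0.423 equivalents by its last reading, so I gave delta a mean ligand of 1.58. Midnight's mean was 0.858.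

Way one took the noon peak as making equal to loss, with making continuing from midnight's first slope, 0.101 /min at one equivalent:

loss = 0.285 /min, N = 2.28, share 30.5%

Way two took midnight's two-exchanged over the one-exchanged it came from, with the 2.00 min reading as the mean across 5.00 min:

rate = 0.0403 /min, N = 0.592, share 62.8%

This N is the lifetime count.

The ways parted. Way one's loss, scaled to midnight, makes 11.2% of two-exchanged, more than the 2.9% read. Quick clearing might hide that, but ligand should speed making and clearing alike, holding one ratio at any ligand. Midnight's ratio lay below winter's, so I trusted way two: way one cheats by keeping the making going.

The forecast gave 57% for alpha, 43% for eta, 41% for delta and 52% for theta: “Alpha looks best, though not by a wide margin.” My 62.8% for delta differed from it.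

The flasks gave 73.8% for alpha, 58.8% for eta, 56.5% for delta and 69.4% for theta, with alpha best.

    starting complex + incoming ligand ⇌ leaving ligand + complex with one exchanged (K = 0.210, k = 0.0530 /M/s)
    complex with one exchanged + incoming ligand ⇌ leaving ligand + complex with two exchanged (K = 45.0, k = 0.0380 /M/s)
    complex with two exchanged + incoming ligand ⇌ leaving ligand + complex with three exchanged (K = 6.30, k = 0.110 /M/s)
    complex with three exchanged + incoming ligand ⇌ leaving ligand + complex with four exchanged (K = 0.300, k = 0.0680 /M/s)
    starting complex + complex with one exchanged ⇌ idle adduct, settled at all times (K = 6.70 /M)

In delta, the first exchange had half of its turnover behind it by 1.32 min, while the onward step had 3.5% of its own behind it after 0.800 min. Starting complex stood at 56.4% at the end of delta, above the 28.1% of a forward count. Delta's share means N = 0.770, above my 0.592.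

For delta's neighbour with 1.20 equiv of incoming ligand, I took off the same fraction of the charge as for delta, 21.1%, and the count gives N = 0.355, a share of 73.8%. The computed share is 73.7%.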